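In the early times of Sunday's run you can watch X go, and it goes so regularly that it pays to work with the fraction left, not the fraction made.

| flask | X | temperature | remark | time |
|---|---|---|---|---|
| Sunday's | 0.075 M | 80 °C | run made earlier |  |
| delta | 0.050 M |  | at 60 °C until 1.5 min, from then on at 100 °C | 5.0 min |
| gamma | 0.050 M | 80 °C |  | 5.0 min |
| alpha | 0.050 M | 100 °C |  | 5.0 min |
| epsilon | 0.050 M | 60 °C |  | 5.0 min |

Sunday's run (percent of the X charged)

| time / s | J / % | X / % |
|---|---|---|
| 15.0 | 10.8 | 43.9 |
| 30.0 | 26.4 | 19.3 |
| 50.0 | 44.7 | 5.1 |
| 60.0 | 50.5 | 3.2 |

(scatter of a reading: 1 percentage point)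

* the flask with the highest amount of J, in percent of the X charged ("all alike" if they lie within 1.5 percentage points) (delta / gamma / alpha / epsilon / all alike)
* final J, as a percentage of the X charged, in delta
* final J, as a percentage of the X charged, in gamma
* final J, as a percentage of the X charged, in alpha
* final J, as a percentage of the X charged, in epsilon

- the earlier runs do not show what temperature does; that part of a forecast is a guess

After 15.0 s, Sunday's flask reads X at 43.9% of the charge, and over the next 15.0 s X keeps 44.0% of what it had. These two equal spans of time leave nearly equal fractions, within the scatter. Read from them, that gives a rate constant k, the fractional loss per unit time, and a halving time h (the usual term is half-life), the time in which X falls to half of whatever is there while the fall stays this regular: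

k = 0.0548 s⁻¹

h = ln(2) / k = 12.7 s at 80 °C

Sunday's run shows one temperature, so the next step is my own guess: h stretches by a factor of 4 going down to 60 °C and shrinks by the same factor going up to 100 °C.

cold h = 4 × h = 50.6 s

This cold halving time, the time I reckon X takes to halve at 60 °C, is what I carry forward.

Now run delta slowly. In the first instants it sits at 60 °C and X is going. J should lag, as it did on Sunday's run, where X and J together fell 54.3% short of the charge at 30.0 s. So part of the charge stood as neither X nor J at that reading.

By the change at 1.5 min, I reckon that delta has had 1.78 halvings: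

fraction of X left = 0.5 ^ (time / cold h) = 29.2%

Then the heat comes. By the same guess the hot h is 3.16 s, so the hot stretch of delta holds 66.4 halvings by my reckoning, far more than the cold one. What heat does to J and to the rest of the charge I cannot reckon from Sunday's run.

The forecast gives yields where I give a fraction left: 64% for delta, 65% for gamma, 64% for alpha, 60% for epsilon, and all alike as the answer for the most J, with the caution “Temperature could shift the yield or destroy J”.

Delta ends at 51.6%, and gamma holds the most J at 66.1%; alpha gives 55.0% and epsilon 43.4%. In delta, J stood at 54.9% after 2.50 min and slipped from there. At the change, delta held X at 45.7%, more than the 29.2% from the cold halving time.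

    X → G (k = 0.445 min⁻¹, Ea = 92.0 kJ mol⁻¹)
    2 X → L (k = 0.915 L mol⁻¹ min⁻¹, Ea = 59.0 kJ mol⁻¹)
    G ⇌ J (K = 5.14, k = 0.304 min⁻¹, Ea = 86.0 kJ mol⁻¹, ΔH = −24.0 kJ mol⁻¹)
    X + G → Q (k = 1.31 L mol⁻¹ min⁻¹, Ea = 47.0 kJ mol⁻¹)
    G ⇌ Z (K = 2.50, k = 0.00436 min⁻¹, Ea = 112 kJ mol⁻¹, ΔH = −41.0 kJ mol⁻¹)
    (constants at 60 °C)

Now read delta earlier, at 80 s, still in the cold. The cold halving time gives 33.4% of X left, and the computed flask holds 49.7%, again more than reckoned.

(The data are simulated on assumed constants.)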